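## Retrosynthetic overview

- The eight C–Br bonds, all ortho to the four phenol oxygens, are disconnected first (electrophilic bromination of the tetraphenol). The phenols come from four methyl ethers and the pyrrole N–H from an N-[2-(trimethylsilyl)ethoxy]methyl (SEM) group.
- Key disconnection: the two bonds from pyrrole C3 and C4 to the 4-methoxyphenyl rings, formed together by twofold palladium-catalysed C–H arylation of the N-SEM 2,5-bis(4-methoxybenzoyl)pyrrole with 4-iodoanisole.
- Structural feature used: once the two aroyl carbonyl carbons sit on C2 and C5, C3–H and C4–H are the only C–H bonds left on the pyrrole ring. They are the carbons that carry the two aryl rings in the target, and each is acidified by the adjacent C=O.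
- The diketone is reached from pyrrole by N-SEM protection, then SEM-directed 2,5-dilithiation and acylation with the Weinreb amide of 4-methoxybenzoic acid.
- No ring is formed: the pyrrole and the four benzene rings are purchased. Bond order is C2/C5–acyl, then C3/C4–aryl, then C–Br.

Key step: step 3

Remark on the chemistry: N,4-dimethoxy-N-methylbenzamide 4 is taken as a purchased reagent (otherwise one step from 4-methoxybenzoyl chloride and N,O-dimethylhydroxylamine hydrochloride). The target is achiral, so no stereocentre has to be set.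

## Route

Step 1
Reactants: 1 pyrrole; 2 2-(trimethylsilyl)ethoxymethyl chloride (SEMCl)
Product: 3 1-{[2-(trimethylsilyl)ethoxy]methyl}-1H-pyrrole
Conditions: NaH (1.2 equiv), DMF, 0 °C; then 2 (1.1 equiv), 0 → 25 °C
Reagents that add atoms: 2-(trimethylsilyl)ethoxymethyl chloride (compound 2), C[Si](C)(C)CCOCCl
Why: NaH deprotonates the pyrrole N–H and the sodium pyrrolide is N-alkylated by the reactive chloromethyl ether (SN2 N-alkylation, standard SEM protection), with no stereocentre formed.

Step 2
Reactants: 3 1-{[2-(trimethylsilyl)ethoxy]methyl}-1H-pyrrole; 4 N,4-dimethoxy-N-methylbenzamide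
Product: 7 [1-{[2-(trimethylsilyl)ethoxy]methyl}-1H-pyrrole-2,5-diyl]bis[(4-methoxyphenyl)methanone], via 2,5-dilithio-1-SEM-pyrrole 5 (not isolated), via dilithium bis(hemiaminal) adduct 6 (not isolated)
Conditions: n-BuLi (2.5 equiv), TMEDA (2.5 equiv), hexane, 0 → 40 °C; then 4 (2.5 equiv), THF, −78 → 0 °C; aq. NH4Cl
Reagents that add atoms: N,4-dimethoxy-N-methylbenzamide (compound 4), COc1ccc(cc1)C(=O)N(C)OC
Why: Directed α,α′-dilithiation of an N-substituted pyrrole (n-BuLi/TMEDA, assisted by the SEM oxygen) gives 5, and each C–Li adds once to the Weinreb amide because the chelated adduct 6 holds until the aqueous quench (Weinreb ketone synthesis); the two hemiaminal carbons of 6 form without control and vanish on hydrolysis.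

Step 3
Reactants: 7 [1-{[2-(trimethylsilyl)ethoxy]methyl}-1H-pyrrole-2,5-diyl]bis[(4-methoxyphenyl)methanone]; 8 4-iodoanisole
Product: 10 [3,4-bis(4-methoxyphenyl)-1-{[2-(trimethylsilyl)ethoxy]methyl}-1H-pyrrole-2,5-diyl]bis[(4-methoxyphenyl)methanone], via 3-monoarylated pyrrole 9 (not isolated)
Conditions: 8 (4 equiv), Pd(OAc)2 (10 mol %), PCy3·HBF4 (20 mol %), CsOPiv (5 equiv), DMA, 130 °C, argon
Reagents that add atoms: 4-iodoanisole (compound 8), COc1ccc(I)cc1
Why: Zerovalent palladium, formed in the flask from Pd(OAc)2 and PCy3, adds oxidatively to the C–I bond of 8, iodide is exchanged for pivalate, and the arylpalladium pivalate cleaves the pyrrole C3–H bond by concerted metalation–deprotonation; reductive elimination forms the C3–aryl bond, and the same cycle on monoarylated 9 forms the C4–aryl bond. The closest known reaction type is the carboxylate-assisted palladium-catalysed direct β-arylation of 2,5-disubstituted N-protected pyrroles with aryl halides. No ring is closed and no stereocentre is formed. Site selectivity is built into 7: the aroyl groups block C2 and C5, so C3–H and C4–H are the only pyrrole C–H bonds, and the adjacent carbonyl groups acidify them for the metalation–deprotonation step. The ortho C–H bonds of the anisoyl rings are less acidic and should react more slowly, the diaryl ketones have no α-hydrogen for enolate arylation, and the N-SEM group prevents N-arylation and formation of an inert palladium pyrrolide. Excess 8 and stoichiometric CsOPiv are used to push the crowded second arylation to completion.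

Step 4
Reactants: 10 [3,4-bis(4-methoxyphenyl)-1-{[2-(trimethylsilyl)ethoxy]methyl}-1H-pyrrole-2,5-diyl]bis[(4-methoxyphenyl)methanone]
Product: 12 [3,4-bis(4-methoxyphenyl)-1H-pyrrole-2,5-diyl]bis[(4-methoxyphenyl)methanone], via N-hydroxymethyl pyrrole 11 (not isolated)
Conditions: TBAF (1 M in THF, 5 equiv), THF, 65 °C; aq. NH4Cl
Reagents that add atoms: none
Why: Fluoride attacks silicon and fragments the SEM group to ethylene and the N-hydroxymethyl alkoxide of 11, which loses formaldehyde easily because the 2,5-diaroylpyrrolide is a stabilised leaving group (fluoride-induced SEM cleavage); doing this before the phenols are unmasked keeps the formaldehyde away from free phenols.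

Step 5
Reactants: 12 [3,4-bis(4-methoxyphenyl)-1H-pyrrole-2,5-diyl]bis[(4-methoxyphenyl)methanone]
Product: 13 [3,4-bis(4-hydroxyphenyl)-1H-pyrrole-2,5-diyl]bis[(4-hydroxyphenyl)methanone]
Conditions: BBr3 (12 equiv), CH2Cl2, −78 → 25 °C; then H2O, 0 °C
Reagents that add atoms: none
Why: BBr3 coordinates each aryl methyl ether oxygen and bromide removes the methyl group by SN2 (Lewis-acid ether cleavage), the excess covering boron bound by the two ketones and the N–H, while diaryl ketones and the pyrrole ring are inert.

Step 6
Reactants: 13 [3,4-bis(4-hydroxyphenyl)-1H-pyrrole-2,5-diyl]bis[(4-hydroxyphenyl)methanone]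
Product: 14 [3,4-bis(3,5-dibromo-4-hydroxyphenyl)-1H-pyrrole-2,5-diyl]bis[(3,5-dibromo-4-hydroxyphenyl)methanone] (target)
Conditions: Br2 (8.5 equiv), AcOH, 25 → 50 °C
Reagents that add atoms: bromine, BrBr
Why: Electrophilic aromatic substitution in which each phenol directs bromine to its two free ortho positions (para is occupied by the pyrrole carbon or the carbonyl carbon), giving the eight C–Br bonds, while the fully substituted pyrrole and the ketones without α-hydrogen offer no other site.

## Compound list

1 | pyrrole | c1cc[nH]c1 | starting material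
2 | 2-(trimethylsilyl)ethoxymethyl chloride (SEMCl) | C[Si](C)(C)CCOCCl | starting material
3 | 1-{[2-(trimethylsilyl)ethoxy]methyl}-1H-pyrrole | C[Si](C)(C)CCOCn1cccc1 | intermediate
4 | N,4-dimethoxy-N-methylbenzamide | COc1ccc(cc1)C(=O)N(C)OC | starting material
5 | 2,5-dilithio-1-{[2-(trimethylsilyl)ethoxy]methyl}-1H-pyrrole (formed in the flask, not isolated) | [Li]c1ccc([Li])n1COCC[Si](C)(C)C | intermediate
6 | dilithium bis(hemiaminal) adduct of 5 with two molecules of 4 (not isolated; diastereomer mixture at the two hemiaminal carbons, erased on hydrolysis) | COc1ccc(cc1)C(O[Li])(N(C)OC)c1ccc(n1COCC[Si](C)(C)C)C(O[Li])(N(C)OC)c1ccc(OC)cc1 | intermediate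
7 | [1-{[2-(trimethylsilyl)ethoxy]methyl}-1H-pyrrole-2,5-diyl]bis[(4-methoxyphenyl)methanone] | COc1ccc(cc1)C(=O)c1ccc(C(=O)c2ccc(OC)cc2)n1COCC[Si](C)(C)C | intermediate
8 | 4-iodoanisole | COc1ccc(I)cc1 | starting material
9 | [3-(4-methoxyphenyl)-1-{[2-(trimethylsilyl)ethoxy]methyl}-1H-pyrrole-2,5-diyl]bis[(4-methoxyphenyl)methanone] (not isolated) | COc1ccc(cc1)C(=O)c1cc(-c2ccc(OC)cc2)c(C(=O)c2ccc(OC)cc2)n1COCC[Si](C)(C)C | intermediate
10 | [3,4-bis(4-methoxyphenyl)-1-{[2-(trimethylsilyl)ethoxy]methyl}-1H-pyrrole-2,5-diyl]bis[(4-methoxyphenyl)methanone] | COc1ccc(cc1)C(=O)c1c(-c2ccc(OC)cc2)c(-c2ccc(OC)cc2)c(C(=O)c2ccc(OC)cc2)n1COCC[Si](C)(C)C | intermediate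
11 | [1-(hydroxymethyl)-3,4-bis(4-methoxyphenyl)-1H-pyrrole-2,5-diyl]bis[(4-methoxyphenyl)methanone] (as its alkoxide, not isolated) | COc1ccc(cc1)C(=O)c1c(-c2ccc(OC)cc2)c(-c2ccc(OC)cc2)c(C(=O)c2ccc(OC)cc2)n1CO | intermediate
12 | [3,4-bis(4-methoxyphenyl)-1H-pyrrole-2,5-diyl]bis[(4-methoxyphenyl)methanone] | COc1ccc(cc1)C(=O)c1[nH]c(C(=O)c2ccc(OC)cc2)c(-c2ccc(OC)cc2)c1-c1ccc(OC)cc1 | intermediate
13 | [3,4-bis(4-hydroxyphenyl)-1H-pyrrole-2,5-diyl]bis[(4-hydroxyphenyl)methanone] | O=C(c1ccc(O)cc1)c1[nH]c(C(=O)c2ccc(O)cc2)c(-c2ccc(O)cc2)c1-c1ccc(O)cc1 | intermediate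
14 | [3,4-bis(3,5-dibromo-4-hydroxyphenyl)-1H-pyrrole-2,5-diyl]bis[(3,5-dibromo-4-hydroxyphenyl)methanone] | O=C(c1cc(Br)c(O)c(Br)c1)c1[nH]c(C(=O)c2cc(Br)c(O)c(Br)c2)c(-c2cc(Br)c(O)c(Br)c2)c1-c1cc(Br)c(O)c(Br)c1 | target

## Step count and risks

Total step count: 6. Longest linear sequence: 6 steps (pyrrole 1 to target 14).

**Steps most likely to fail**

1. Step 3 (twofold C–H arylation). The second arylation may stall, because the remaining C4–H lies between the new aryl ring and an aroyl group. Palladium may also be diverted into ketone-directed ortho-palladation of the anisoyl rings, or be slowed by accumulating iodide. Fallback (halogenation and cross-coupling in place of C–H activation), setting out from 7: twofold electrophilic bromination of the pyrrole β positions (NBS, DMF, 0 → 25 °C) should give [3,4-dibromo-1-{[2-(trimethylsilyl)ethoxy]methyl}-1H-pyrrole-2,5-diyl]bis[(4-methoxyphenyl)methanone] F1. A twofold Suzuki–Miyaura coupling with (4-methoxyphenyl)boronic acid (Pd(PPh3)4, K3PO4, dioxane/H2O, 90 °C) then returns to the route at 10.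

2. Step 2 (dilithiation and double acylation). The second deprotonation may be incomplete, or metalation may occur at a β position or at the SEM methylene, giving mixtures of mono- and diacylated material. Fallback (C-acylation of the N-magnesiated pyrrole in place of lithiation), setting out from 1: pyrrole is converted with EtMgBr (THF, 0 °C) into pyrrolylmagnesium bromide and acylated with 4-methoxybenzoyl chloride to (4-methoxyphenyl)(1H-pyrrol-2-yl)methanone F2. A second round of EtMgBr and 4-methoxybenzoyl chloride, which under magnesium coordination should acylate the remaining α position, gives 1H-pyrrole-2,5-diylbis[(4-methoxyphenyl)methanone] F3. N-Alkylation with SEMCl 2 (NaH, DMF, 0 → 25 °C) returns to the route at 7.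

3. Step 4 (SEM removal). Fluoride-induced fragmentation may be slow at the nitrogen crowded by two aroyl groups, or the reaction may stop at the N-hydroxymethyl stage and re-add formaldehyde. Fallback (Lewis-acid global deprotection in place of fluoride), setting out from 10: excess BBr3 (CH2Cl2, −78 → 25 °C) cleaves the SEM ether and the four methyl ethers in one operation. Water quench should leave [1-(hydroxymethyl)-3,4-bis(4-hydroxyphenyl)-1H-pyrrole-2,5-diyl]bis[(4-hydroxyphenyl)methanone] F4. Brief treatment with K2CO3 in MeOH at 0 °C expels formaldehyde and returns to the route at 13, so that 12 is bypassed.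

## Further compounds

F1 | step 3 | [3,4-dibromo-1-{[2-(trimethylsilyl)ethoxy]methyl}-1H-pyrrole-2,5-diyl]bis[(4-methoxyphenyl)methanone] | COc1ccc(cc1)C(=O)c1c(Br)c(Br)c(C(=O)c2ccc(OC)cc2)n1COCC[Si](C)(C)C
F2 | step 2 | (4-methoxyphenyl)(1H-pyrrol-2-yl)methanone | COc1ccc(cc1)C(=O)c1ccc[nH]1
F3 | step 2 | 1H-pyrrole-2,5-diylbis[(4-methoxyphenyl)methanone] | COc1ccc(cc1)C(=O)c1ccc([nH]1)C(=O)c1ccc(OC)cc1
F4 | step 4 | [1-(hydroxymethyl)-3,4-bis(4-hydroxyphenyl)-1H-pyrrole-2,5-diyl]bis[(4-hydroxyphenyl)methanone] | O=C(c1ccc(O)cc1)c1c(-c2ccc(O)cc2)c(-c2ccc(O)cc2)c(C(=O)c2ccc(O)cc2)n1CO
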